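The earlier runs and the new flask were generated by integration on assumed constants; scatter was added.

Compare two amounts: the catalyst charged, and the catalyst the added ligand has captured at the conversion asked about.

the same everywhere: substrate 0.014 M; added ligand 0.27 mM
- west: catalyst 1 mol%; run made earlier
- south-east: catalyst 1.5 mol%; run made earlier
- flask: catalyst 2 mol%

- west (time / s: target / %): 10.0: 52.9; 12.0: 56.0; 20.0: 66.2; 30.0: 74.7; 50.0: 86.6; 80.0: 92.9
- south-east (time / s: target / %): 10.0: 79.2; 12.0: 82.0; 20.0: 92.9; 30.0: 97.1; 50.0: 97.8; 80.0: 100.7

(each reading ± 1 percentage point)

* apparent order in catalyst when 30% of the substrate are converted (percent change of the rate of making target for one percent more catalyst charged)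

1. Substrate and added ligand both react with free catalyst, so I integrated the two forward rates against each other. This gave ln(c substrate at start / c substrate) = ρ · ln(c added ligand at start / c added ligand). Here ρ is the capture ratio, a selectivity factor.

2. I read ρ from the west run. Between 20.0 s and 50.0 s, ln(1/(1 − conversion)) rose at 0.0308 s⁻¹. Extrapolated back, the line met zero time at 0.468. I assumed the burst ended once the added ligand had taken the west charge of 0.140 mM. That gave ρ = 0.640, a reading with the scatter of its points.

3. At 30% conversion in the flask, this ρ puts 0.115 mM in idle complex, out of 0.280 mM catalyst charged. I took that captured amount as independent of the charge. The order is then the charge over the uncaptured charge, my titration order: 1.70.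

4. The forecast said 1.8, above mine, and held that “ligand capture is not instantaneous”.

5. The flask gave 1.2.

    2 catalyst ⇌ resting dimer, settled at all times (K = 1800 M⁻¹)
    catalyst + added ligand ⇌ idle complex (K = 2.20 × 10⁵ M⁻¹, k = 9700 M⁻¹ s⁻¹)
    substrate + catalyst → catalyst + target (k = 6700 M⁻¹ s⁻¹)

That is below my titration order of 1.70. The run without the path to idle complex gave 0.72, so capture by the added ligand has the largest single effect on the order, 0.524. The run without the resting dimer gave 1.6, so the binding of catalyst into the resting dimer is part of the gap. Removing that binding moved the order by 0.38.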